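## Plan

- Retrosynthesis: ring B is a 2-methoxy-1,4-benzoquinone with hydrogen on C3' and C6' and chromanone C2 on C1'. Cutting C1'–C2' unfolds it to a 4-alkynyl-4-hydroxy-3-methoxycyclobut-2-enone (C2'–C5' are the four-membered ring, C6' and C1' the alkyne); this H/OMe/H pattern is what permits a thermal ring expansion.
- Further cuts: C5'–C6' (lithium acetylide onto the ketone-like carbonyl of methyl semisquarate), C1'–C2 (alkyne onto C2 of a chromone), then O1–C2 and C2–C3 of ring C (formate supplies C2), and the two C-methyls and the 7-O-methyl of phloroacetophenone.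
- Forward: ring A is methylated, ring C is closed as the chromone, the alkyne is added at C2, the cyclobutenone is attached, ring B is closed last by heating, and the 5-O-MOM group is removed.
- Stereochemistry: C2 (S), the only stereocentre of the target, comes from a copper-catalysed enantioselective alkynylation of the 4-silyloxybenzopyrylium ion. The C4 ketone is held as its carbinol while organolithium base is present (a ketal of this donor-rich, peri-hindered aryl ketone is not relied on) and is restored before the ring expansion.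

Key step: step 10

Assumption: the sense of induction of the P,N ligand in step 5 is not asserted; the StackPhos antipode that leads to the 2S adduct is the one used.

Remark: C4 in 12, 13, 17 and 18 is drawn as the expected 2,4-cis (4S) epimer. Its configuration, and that of the cyclobutenone carbinol carbon, is immaterial because both centres become trigonal again in steps 9 and 10.

## Route

Step 1
Reactants: 1 2',4',6'-trihydroxyacetophenone
Product: 3 2',4',6'-trihydroxy-3',5'-dimethylacetophenone, via mono-C-methyl ketone 2 (not isolated)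
Conditions: NaOMe (3 equiv), MeI (2.2 equiv), MeOH, 0 °C → reflux
Reagents that add atoms: iodomethane, CI
Why: Acylphloroglucinol phenoxides alkylate on carbon at the two free ring positions in methanol (C-methylation of a phloroglucinol), and limiting MeI to two equivalents should hold back geminal over-methylation.

Step 2
Reactants: 3 2',4',6'-trihydroxy-3',5'-dimethylacetophenone
Product: 4 2',6'-dihydroxy-4'-methoxy-3',5'-dimethylacetophenone
Conditions: Me2SO4 (1.0 equiv), K2CO3 (1.0 equiv), acetone, rt
Reagents that add atoms: dimethyl sulfate, COS(=O)(=O)OC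
Why: Williamson etherification with one equivalent of reagent should take the 4'-hydroxyl, the most acidic one and the only one that cannot hydrogen-bond to the acetyl oxygen, leaving a symmetric 2',6'-diol.

Step 3
Reactants: 4 2',6'-dihydroxy-4'-methoxy-3',5'-dimethylacetophenone
Product: 6 5-hydroxy-7-methoxy-6,8-dimethyl-4H-chromen-4-one, via hemiacetal 5 (not isolated)
Conditions: NaH (5 equiv), HCO2Et, THF, 0 → 40 °C; then 6 M HCl, MeOH, 50 °C
Reagents that add atoms: ethyl formate, CCOC=O
Why: Claisen condensation of the ketone enolate with ethyl formate gives the β-keto aldehyde as its cyclic hemiacetal 5, which acid dehydrates to the 2,3-unsubstituted chromone (the classical formate route, which tolerates a second ortho phenoxide).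

Step 4
Reactants: 6 5-hydroxy-7-methoxy-6,8-dimethyl-4H-chromen-4-one
Product: 7 7-methoxy-5-(methoxymethoxy)-6,8-dimethyl-4H-chromen-4-one
Conditions: NaH, MOMCl, DMF, 0 °C → rt
Reagents that add atoms: chloromethyl methyl ether, COCCl
Why: O-Alkylation of the sodium phenoxide with MOMCl, with NaH in DMF chosen because the 5-hydroxyl is hydrogen-bonded to the C4 carbonyl and weak bases leave it untouched.

Step 5
Reactants: 7 7-methoxy-5-(methoxymethoxy)-6,8-dimethyl-4H-chromen-4-one; 8 trimethylsilylacetylene
Product: 11 (2S)-7-methoxy-5-(methoxymethoxy)-6,8-dimethyl-2-[(trimethylsilyl)ethynyl]chroman-4-one, via benzopyrylium triflate 9 (not isolated), via silyl enol ether 10 (not isolated)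
Conditions: TBSOTf (1.1 equiv), toluene, rt; then CuI (5 mol%), StackPhos (6 mol%), iPr2NEt, 8, −78 → −40 °C; then 0.5 M aq. HCl, THF, 0 °C
Reagents that add atoms: none
Why: O-Silylation turns the chromone into the 4-silyloxybenzopyrylium ion 9, the monovalent copper acetylide formed from CuI, amine and 8 adds at C2 within the chiral P,N-ligand environment (copper-catalysed enantioselective alkynylation of chromones), which sets the 2S configuration, and brief dilute acid hydrolyses enol ether 10 without touching the MOM ether.

Step 6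
Reactants: 11 (2S)-7-methoxy-5-(methoxymethoxy)-6,8-dimethyl-2-[(trimethylsilyl)ethynyl]chroman-4-one
Product: 13 (2S,4S)-2-ethynyl-7-methoxy-5-(methoxymethoxy)-6,8-dimethylchroman-4-ol, via silylalkynyl chromanol 12 (not isolated)
Conditions: NaBH4, MeOH/THF, 0 °C; then K2CO3 (0.3 equiv), MeOH, rt
Reagents that add atoms: none
Why: Borohydride reduction of the aryl ketone (axial hydride delivery, mainly the 2,4-cis alcohol) removes the enolisable β-aryloxy ketone that would ring-open and racemise C2 under strong base, and methanolic carbonate then cleaves the C(sp)–Si bond.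

Step 7
Reactants: 14 dimethyl squarate (3,4-dimethoxycyclobut-3-ene-1,2-dione)
Product: 16 3-methoxycyclobut-3-ene-1,2-dione (methyl semisquarate), via hydroxycyclobutenone 15 (not isolated)
Conditions: LiAlH(OtBu)3 (1.0 equiv), THF, −78 → −20 °C; then 12 M HCl, CH2Cl2, rt
Reagents that add atoms: none
Why: The bulky hydride reduces one carbonyl only, and acid then ionises the allylic carbinol and hydrolyses the resulting oxocarbenium with loss of methanol (the established reduction and 1,2-carbonyl transposition from squarate diesters to semisquarate esters).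

Step 8
Reactants: 13 (2S,4S)-2-ethynyl-7-methoxy-5-(methoxymethoxy)-6,8-dimethylchroman-4-ol; 16 3-methoxycyclobut-3-ene-1,2-dione
Product: 18 4-hydroxy-4-{[(2S,4S)-4-hydroxy-7-methoxy-5-(methoxymethoxy)-6,8-dimethylchroman-2-yl]ethynyl}-3-methoxycyclobut-2-en-1-one (both carbinol epimers), via dilithio alkoxide acetylide 17 (not isolated)
Conditions: n-BuLi (2.05 equiv), THF, −78 °C; then 16 (1.1 equiv), −78 °C; sat. aq. NH4Cl at −78 °C
Reagents that add atoms: none
Why: The acetylide carbon of the dianion adds 1,2 to the carbonyl next to the methoxy-bearing carbon of 16, which is the more electrophilic one because the other is a vinylogous ester (the usual regiochemistry of organolithium addition to alkoxycyclobutenediones), while the hindered lithium alkoxide stays inert at −78 °C and the new carbinol centre forms unselectively.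

Step 9
Reactants: 18 4-hydroxy-4-{[(2S,4S)-4-hydroxy-7-methoxy-5-(methoxymethoxy)-6,8-dimethylchroman-2-yl]ethynyl}-3-methoxycyclobut-2-en-1-one
Product: 19 4-hydroxy-3-methoxy-4-{[(2S)-7-methoxy-5-(methoxymethoxy)-6,8-dimethyl-4-oxochroman-2-yl]ethynyl}cyclobut-2-en-1-one (both carbinol epimers)
Conditions: Dess–Martin periodinane, NaHCO3, CH2Cl2, 0 °C → rt
Reagents that add atoms: none
Why: Dess–Martin oxidation converts the secondary benzylic alcohol into the aryl ketone under buffered, non-basic conditions and cannot oxidise the tertiary carbinol.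

Step 10
Reactants: 19 4-hydroxy-3-methoxy-4-{[(2S)-7-methoxy-5-(methoxymethoxy)-6,8-dimethyl-4-oxochroman-2-yl]ethynyl}cyclobut-2-en-1-one
Product: 22 2-methoxy-5-[(2S)-7-methoxy-5-(methoxymethoxy)-6,8-dimethyl-4-oxochroman-2-yl]cyclohexa-2,5-diene-1,4-dione, via ene-yne ketene 20 (not isolated), via diradical 21 (not isolated)
Conditions: PhMe (0.01 M, degassed), 110 °C
Reagents that add atoms: none
Why: Conrotatory four-electron electrocyclic opening of the cyclobutenone, with the carbinol hydroxyl rotating outward, should give the (Z)-ene-yne ketene 20 in which the alkyne lies cis to the ketene. The ketene carbon (future C2') then bonds to the distal alkyne carbon (future C1', the one carrying chromanone C2), closing ring B in the six-membered mode to the aryl/phenoxyl diradical 21, and transfer of the hydroxyl hydrogen to the ring carbon radical (C6') gives the quinone. This is the Moore rearrangement of 4-alkynyl-4-hydroxycyclobutenones to 1,4-benzoquinones, applied here to a semisquarate-derived member with hydrogen on the cyclobutenone C2. No stereocentre is created: the carbinol centre is destroyed and chromanone C2 is a spectator under neutral, base-free heating. The selectivity needed is six- over five-membered closure (quinone, not alkylidenecyclopentenedione), and the sp3 chromanyl carbon on the alkyne terminus secures it because it cannot stabilise the vinyl radical of the five-membered path. The methoxyl ends up para to the chromanyl carbon because the acetylide was attached next to the methoxy-bearing carbon in step 8.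

Step 11
Reactants: 22 2-methoxy-5-[(2S)-7-methoxy-5-(methoxymethoxy)-6,8-dimethyl-4-oxochroman-2-yl]cyclohexa-2,5-diene-1,4-dione
Product: 23 2-[(2S)-5-hydroxy-7-methoxy-6,8-dimethyl-4-oxochroman-2-yl]-5-methoxycyclohexa-2,5-diene-1,4-dione (target)
Conditions: HCl (1.25 M in MeOH), CH2Cl2/MeOH, 0 °C → rt
Reagents that add atoms: none
Why: Acid-catalysed acetal exchange with methanol removes the MOM group, which the peri carbonyl activates, while methanol as solvent makes any exchange of the quinone methoxyl degenerate and C2 is not epimerised under acid.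

## Compound list

1 | 2',4',6'-trihydroxyacetophenone | CC(=O)c1c(O)cc(O)cc1O | starting material
2 | 2',4',6'-trihydroxy-3'-methylacetophenone | CC(=O)c1c(O)cc(O)c(C)c1O | intermediate
3 | 2',4',6'-trihydroxy-3',5'-dimethylacetophenone | CC(=O)c1c(O)c(C)c(O)c(C)c1O | intermediate
4 | 2',6'-dihydroxy-4'-methoxy-3',5'-dimethylacetophenone | CC(=O)c1c(O)c(C)c(OC)c(C)c1O | intermediate
5 | 2,5-dihydroxy-7-methoxy-6,8-dimethylchroman-4-one (racemic hemiacetal) | O=C1CC(O)Oc2c(C)c(OC)c(C)c(O)c12 | intermediate
6 | 5-hydroxy-7-methoxy-6,8-dimethyl-4H-chromen-4-one | O=c1ccoc2c(C)c(OC)c(C)c(O)c12 | intermediate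
7 | 7-methoxy-5-(methoxymethoxy)-6,8-dimethyl-4H-chromen-4-one | COCOc1c(C)c(OC)c(C)c2occc(=O)c12 | intermediate
8 | trimethylsilylacetylene | C#C[Si](C)(C)C | starting material
9 | 4-(tert-butyldimethylsilyloxy)-7-methoxy-5-(methoxymethoxy)-6,8-dimethylchromenylium triflate | CC(C)(C)[Si](C)(C)Oc1cc[o+]c2c(C)c(OC)c(C)c(OCOC)c12.[O-]S(=O)(=O)C(F)(F)F | intermediate
10 | (2S)-4-(tert-butyldimethylsilyloxy)-7-methoxy-5-(methoxymethoxy)-6,8-dimethyl-2-[(trimethylsilyl)ethynyl]-2H-chromene | C[Si](C)(C)C#C[C@@H]1C=C(O[Si](C)(C)C(C)(C)C)c2c(OCOC)c(C)c(OC)c(C)c2O1 | intermediate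
11 | (2S)-7-methoxy-5-(methoxymethoxy)-6,8-dimethyl-2-[(trimethylsilyl)ethynyl]chroman-4-one | C[Si](C)(C)C#C[C@@H]1CC(=O)c2c(OCOC)c(C)c(OC)c(C)c2O1 | intermediate
12 | (2S,4S)-7-methoxy-5-(methoxymethoxy)-6,8-dimethyl-2-[(trimethylsilyl)ethynyl]chroman-4-ol | C[Si](C)(C)C#C[C@@H]1C[C@H](O)c2c(OCOC)c(C)c(OC)c(C)c2O1 | intermediate
13 | (2S,4S)-2-ethynyl-7-methoxy-5-(methoxymethoxy)-6,8-dimethylchroman-4-ol | C#C[C@@H]1C[C@H](O)c2c(OCOC)c(C)c(OC)c(C)c2O1 | intermediate
14 | dimethyl squarate (3,4-dimethoxycyclobut-3-ene-1,2-dione) | COc1c(OC)c(=O)c1=O | starting material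
15 | 4-hydroxy-2,3-dimethoxycyclobut-2-en-1-one (racemic) | COC1=C(OC)C(=O)C1O | intermediate
16 | 3-methoxycyclobut-3-ene-1,2-dione (methyl semisquarate) | COC1=CC(=O)C1=O | intermediate
17 | dilithium salt of 13 (lithium C4-alkoxide, lithium acetylide) | [Li]C#C[C@@H]1C[C@H](O[Li])c2c(OCOC)c(C)c(OC)c(C)c2O1 | intermediate
18 | 4-hydroxy-4-{[(2S,4S)-4-hydroxy-7-methoxy-5-(methoxymethoxy)-6,8-dimethylchroman-2-yl]ethynyl}-3-methoxycyclobut-2-en-1-one (both carbinol epimers) | COC1=CC(=O)C1(O)C#C[C@@H]1C[C@H](O)c2c(OCOC)c(C)c(OC)c(C)c2O1 | intermediate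
19 | 4-hydroxy-3-methoxy-4-{[(2S)-7-methoxy-5-(methoxymethoxy)-6,8-dimethyl-4-oxochroman-2-yl]ethynyl}cyclobut-2-en-1-one (both carbinol epimers) | COC1=CC(=O)C1(O)C#C[C@@H]1CC(=O)c2c(OCOC)c(C)c(OC)c(C)c2O1 | intermediate
20 | (Z)-ene-yne ketene: 4-hydroxy-3-methoxy-6-[(2S)-chromanon-2-yl]hexa-1,3-dien-5-yn-1-one, chromanone substituted as in 19 | O=C=C/C(OC)=C(/O)C#C[C@@H]1CC(=O)c2c(OCOC)c(C)c(OC)c(C)c2O1 | intermediate
21 | aryl/phenoxyl diradical: 4-hydroxy-5-methoxy-2-[(2S)-chromanon-2-yl]phenoxyl with a carbon radical at ring position 3, chromanone substituted as in 19 | [O]c1cc(OC)c(O)[c]c1[C@@H]1CC(=O)c2c(OCOC)c(C)c(OC)c(C)c2O1 | intermediate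
22 | 2-methoxy-5-[(2S)-7-methoxy-5-(methoxymethoxy)-6,8-dimethyl-4-oxochroman-2-yl]cyclohexa-2,5-diene-1,4-dione | COC1=CC(=O)C([C@@H]2CC(=O)c3c(OCOC)c(C)c(OC)c(C)c3O2)=CC1=O | intermediate
23 | 2-[(2S)-5-hydroxy-7-methoxy-6,8-dimethyl-4-oxochroman-2-yl]-5-methoxycyclohexa-2,5-diene-1,4-dione | COC1=CC(=O)C([C@@H]2CC(=O)c3c(O)c(C)c(OC)c(C)c3O2)=CC1=O | target

## Step count and risks

Total: 11 steps. Longest linear sequence: 10 steps (steps 1–6 and 8–11, from 1); step 7 is a one-step branch from 14 that joins at step 8.

Steps most likely to fail: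

1. Step 5. The process at risk is insufficient enantiofacial discrimination when the copper acetylide adds to this hindered, electron-rich benzopyrylium ion. Fallback: setting out from 7, the same silyl triflate activation and CuI/iPr2NEt alkynylation with 8, run without chiral ligand, would give the racemic silyl enol ether F1 and, after the same dilute acid hydrolysis, the racemic chromanone F2. Asymmetric transfer hydrogenation of F2 with RuCl(p-cymene)[(S,S)-TsDPEN] and HCO2Na in MeOH/H2O, stopped near half conversion as a kinetic resolution, should reduce the 2S ketone faster to the 2,4-cis alcohol. The route is rejoined at 12, which is then desilylated with K2CO3/MeOH as in step 6.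

2. Step 8. The process at risk is diversion of the semisquarate by the C4 lithium alkoxide, or attack of the acetylide at the vinylogous ester carbonyl or the unsubstituted ring carbon. Fallback: setting out from 13, TESCl and imidazole in DMF would give the triethylsilyl ether F3. One equivalent of n-BuLi at −78 °C would give the monolithium acetylide F4, which has no second nucleophilic site, and addition to 16 would give the silyl-protected carbinol F5. TBAF buffered with AcOH in THF at 0 °C would remove the silyl group and return to the route at 18.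

3. Step 10. The process at risk is closure of the ene-yne ketene in the five-membered mode, or loss of the monosubstituted ketene to intermolecular reactions at the temperature required. Fallback: setting out from 7, conjugate addition of 2,4,5-trimethoxyphenylboronic acid catalysed by Pd(OCOCF3)2 and t-BuPyOx (the antipode giving 2S) in ClCH2CH2Cl/H2O at 60 °C would give the (2S)-2-(2,4,5-trimethoxyphenyl)chromanone F6. Oxidative demethylation with (NH4)2Ce(NO3)6 in MeCN/H2O at 0 °C should convert the para-dimethoxy pair of that ring into the quinone carbonyls and keep the third methoxyl, returning to the route at 22.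

## Further compounds

F1 | step 5 | racemic 4-(tert-butyldimethylsilyloxy)-7-methoxy-5-(methoxymethoxy)-6,8-dimethyl-2-[(trimethylsilyl)ethynyl]-2H-chromene | C[Si](C)(C)C#CC1C=C(O[Si](C)(C)C(C)(C)C)c2c(OCOC)c(C)c(OC)c(C)c2O1
F2 | step 5 | racemic 7-methoxy-5-(methoxymethoxy)-6,8-dimethyl-2-[(trimethylsilyl)ethynyl]chroman-4-one | C[Si](C)(C)C#CC1CC(=O)c2c(OCOC)c(C)c(OC)c(C)c2O1
F3 | step 8 | (2S,4S)-2-ethynyl-7-methoxy-5-(methoxymethoxy)-6,8-dimethyl-4-(triethylsilyloxy)chroman | C#C[C@@H]1C[C@H](O[Si](CC)(CC)CC)c2c(OCOC)c(C)c(OC)c(C)c2O1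
F4 | step 8 | lithium acetylide of F3 | [Li]C#C[C@@H]1C[C@H](O[Si](CC)(CC)CC)c2c(OCOC)c(C)c(OC)c(C)c2O1
F5 | step 8 | 4-hydroxy-3-methoxy-4-{[(2S,4S)-7-methoxy-5-(methoxymethoxy)-6,8-dimethyl-4-(triethylsilyloxy)chroman-2-yl]ethynyl}cyclobut-2-en-1-one (both carbinol epimers) | COC1=CC(=O)C1(O)C#C[C@@H]1C[C@H](O[Si](CC)(CC)CC)c2c(OCOC)c(C)c(OC)c(C)c2O1
F6 | step 10 | (2S)-7-methoxy-5-(methoxymethoxy)-6,8-dimethyl-2-(2,4,5-trimethoxyphenyl)chroman-4-one | COc1cc(OC)c([C@@H]2CC(=O)c3c(OCOC)c(C)c(OC)c(C)c3O2)cc1OC
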